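Friday's flask cannot have turned the substrate it lost into ring: by 15.0 min it has lost 32.0% of its charge, while ring reads 4%. Substrate therefore has a second way out.

| flask | substrate | gas | remark | time |
|---|---|---|---|---|
| Saturday's | 0.0062 M | 3.1 mM (held) | run made earlier |  |
| Tuesday's | 0.024 M | 3.1 mM (held) | run made earlier |  |
| Friday's | 0.075 M | 3.1 mM (held) | run made earlier |  |
| north-west | 0.0060 M | 3.1 mM (held) |  | 20 min |
| north | 0.012 M | 3.1 mM (held) |  | 20 min |
| south-east | 0.025 M | 3.1 mM (held) |  | 20 min |
| north-east | 0.050 M | 3.1 mM (held) |  | 20 min |
| west | 0.10 M | 3.1 mM (held) |  | 20 min |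

| run | time / min | ring / % | substrate / % |
|---|---|---|---|
| Saturday's | 1.33 | 2 | 100 |
| Saturday's | 4.00 | 0 | 93 |
| Saturday's | 6.00 | 2 | 88 |
| Saturday's | 10.0 | 9 | 72 |
| Saturday's | 15.0 | 20 | 62 |
| Tuesday's | 3.00 | 1 | 94 |
| Tuesday's | 6.00 | 2 | 89 |
| Tuesday's | 8.00 | 6 | 79 |
| Tuesday's | 12.0 | 14 | 70 |
| Tuesday's | 15.0 | 15 | 63 |
| Friday's | 1.00 | 0 | 100 |
| Friday's | 2.00 | 4 | 102 |
| Friday's | 4.00 | 1 | 96 |
| Friday's | 8.00 | 4 | 89 |
| Friday's | 15.0 | 4 | 68 |

(scatter of a reading: 2 percentage points)

- at the start none of the gas is in solution
- a reading or a percentage of ring counts all its forms, free or not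
- the concentration of ring that is asked is that of its free form alone
- "hardly changes" means that all values lie within two and a half points (for a concentration: within two and a half percent of the largest)
- a reading of substrate is of its free form alone

1. [ring] (only what is free in solution) at the end for north-west, north, south-east, north-east, west, in this order
2. the shape of the row from first to last (hardly changes / rises, then falls / rises all the way / falls all the way / falls, then rises)

Saturday's flask at 15.0 min has lost 38.0% and reads 20% of ring, a ratio of 0.526. This ratio, ring read per substrate lost, is the ring share, or selectivity for ring. Tuesday's flask gives 0.405 and Friday's 0.125, so the share falls as the charge rises .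

An objection: ring trails substrate, so the share may simply grow with time. Saturday's flask had 0.321 at 10.0 min, which supports the doubt. Tuesday's flask had 0.467 at 12.0 min and then read 0.405, but that dip of 0.0613 stands beside a scatter of 0.0541 on this ratio, so it shows no real fall. The doubt stands: the share read at 15.0 min is carried to 20 min for want of a later reading, and the ring reckoned from it may come out low.

Reaching 20 min also needs a lifetime for substrate. The slow start would distort a reckoning from zero, so Saturday's last stretch serves: the time between its readings over the logarithm of their ratio gives 33.4 min. The remaining 5.00 min are 0.150 of a lifetime, so substrate keeps a factor 0.861.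

North-west, with Saturday's share, then holds 53.4% of substrate and about 0.00147 M of ring. South-east, with Tuesday's share, holds about 0.00464 M. Both amounts include bound ring, so the free row stands lower by a part that no reading shows. At the top, Friday's ring at 15.0 min is 0.00300 M against Tuesday's 0.00360 M, but the scatter of 2 percentage points is half of that reading. This reckoning therefore commits, weakly, to a row that rises and then falls.

The forecast reads 0.0018 M, 0.003 M, 0.0034 M, 0.003 M, 0.0025 M, rises, then falls, and says of its decline: “This binding is a guess”. The flask gives 0.00146 M, 0.00246 M, 0.00364 M, 0.00404 M, 0.00301 M: rises, then falls, turning at 0.044 M.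

    substrate + ring ⇌ idle adduct, settled at all times (K = 22.0 /M)
    substrate + activator → activated form (k = 0.190 /M/s)
    substrate + activated form → open dimer (k = 0.0320 /M/s)
    activated form → ring (k = 0.00180 /s)
    gas ⇌ activator, rate k5*(csat - [activator]) (kL = 0.0100 /s)

North-west has a ring share of 0.335 at 10.0 min, and at 20.0 min it holds 25.9% of ring, bound form counted, with 52% of substrate left, a share of 0.540, so its share grows with time, against Saturday's 0.526 read at 15.0 min. South-east at 20.0 min holds 18.8% with 53% left, a share of 0.400 against Tuesday's 0.405 read at 15.0 min, and its free ring stands at 0.00364 M.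

Readings and results are calculated for substances that don't exist; scatter was added.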